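**Retrosynthetic overview** (ring A = benzo ring of the chromone, ring C = γ-pyrone ring, ring B = benzoic acid ring)
1. Last disconnection: the four phenolic OH groups are carried as benzyl ethers. The air- and decarboxylation-sensitive trihydroxybenzoic acid is therefore released only at the end, by neutral hydrogenolysis.
2. Key disconnection: at C2 of ring C both the exocyclic CH2–C2 bond and the ring bond O1–C2 are cut. This leads back to a laterally lithiated o-toluic acid (ring B with its CH3, the carboxylate as activating group) and to the open-chain α-oxoketene dithioacetal ArC(=O)CH=C(SMe)2 of the ring-A acetophenone.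
3. Enabling feature: C2 bears only O1, C3 and the benzylic CH2 and is the β-carbon of the C2=C3–C4=O enone, so a C(SMe)2 carbon at the thioester oxidation level can be substituted twice, first by carbon and then by the ring-A oxygen. The CH2 carbon sits on ring B ortho to the carboxyl carbon and is therefore a vinylogous acetate position that can be deprotonated, with the same polarity as the polyketide chain extension presumed for this bond.
4. Fragments: 5-heptylresorcinol → C-acetylation, 4-O-benzylation, CS2/MeI (CS2 supplies C2). Methyl orsellinate → para-hydroxylation (Elbs), tri-O-benzylation, saponification.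
5. Ring order: both benzene rings are bought. Ring C is the only ring made, and it closes in the key step.

Key step: step 7

Remark on the chemistry: the target has no stereocentre, no stereogenic axis and no configurable double bond. It is achiral, so no step has to control configuration.

Step 1
Reactants: 1 5-heptylbenzene-1,3-diol (5-heptylresorcinol)
Product: 3 1-(2,4-dihydroxy-6-heptylphenyl)ethan-1-one, via ketiminium chloride 2 (not isolated)
Conditions: MeCN, ZnCl2, HCl (g), Et2O, 0 °C → rt; then H2O, reflux
Reagents that add atoms: acetonitrile CC#N; water O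
Why: Houben–Hoesch acylation, in which the ZnCl2/HCl-activated nitrile should attack the resorcinol carbon that is para to one OH and ortho to the other (next to the heptyl chain) rather than the carbon between the two OH groups, as is usual for 5-alkylresorcinols, and hydrolysis of ketiminium salt 2 gives the methyl ketone.

Step 2
Reactants: 3 1-(2,4-dihydroxy-6-heptylphenyl)ethan-1-one
Product: 4 1-[4-(benzyloxy)-2-heptyl-6-hydroxyphenyl]ethan-1-one
Conditions: BnBr (1.05 equiv), K2CO3, acetone, reflux
Reagents that add atoms: benzyl bromide BrCc1ccccc1
Why: Williamson etherification, in which the OH ortho to the acetyl group is held in a hydrogen bond to the carbonyl oxygen and is much less nucleophilic, so one equivalent of benzyl bromide should alkylate only the para OH.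

Step 3
Reactants: 4 1-[4-(benzyloxy)-2-heptyl-6-hydroxyphenyl]ethan-1-one
Product: 5 1-[4-(benzyloxy)-2-heptyl-6-hydroxyphenyl]-3,3-bis(methylsulfanyl)prop-2-en-1-one
Conditions: t-BuOK (3.1 equiv), CS2, THF, 0 °C; MeI (2.05 equiv), 0 °C; cold 1 M HCl
Reagents that add atoms: carbon disulfide S=C=S; iodomethane CI
Why: α-Oxoketene dithioacetal synthesis (enolate thiocarboxylation with CS2, then double S-methylation), in which the soft ene-dithiolate is methylated much faster than the hindered, chelated phenoxide, and the low temperature and acidic quench keep the phenol from adding to the new C(SMe)2 carbon.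

Step 4
Reactants: 6 methyl 2,4-dihydroxy-6-methylbenzoate (methyl orsellinate)
Product: 8 methyl 3,4,6-trihydroxy-2-methylbenzoate, via potassium aryl sulfate 7 (not isolated)
Conditions: K2S2O8 (1.1 equiv), aq KOH, 0 °C → rt, N2; HCl to pH 4, extraction of unchanged 6; then aq HCl, 85 °C
Reagents that add atoms: potassium peroxodisulfate [K+].[K+].[O-]S(=O)(=O)OOS(=O)(=O)[O-]
Why: Elbs persulfate oxidation, in which peroxodisulfate attacks para to an ionised OH, the only free para position (C5 of 6, para to the 2-OH and flanked by the 4-OH and the CH3 group) is the one required, and acid then hydrolyses aryl sulfate 7 while the hindered methyl ester survives.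

Step 5
Reactants: 8 methyl 3,4,6-trihydroxy-2-methylbenzoate
Product: 9 methyl 3,4,6-tris(benzyloxy)-2-methylbenzoate
Conditions: BnBr (3.6 equiv), K2CO3, DMF, 60 °C, Ar
Reagents that add atoms: benzyl bromide BrCc1ccccc1
Why: Threefold Williamson etherification in a dipolar aprotic solvent, run under argon because the anion of the hydroxyhydroquinone 8 autoxidises, with excess reagent and heating so that the hydrogen-bonded OH next to the ester also reacts.

Step 6
Reactants: 9 methyl 3,4,6-tris(benzyloxy)-2-methylbenzoate
Product: 10 3,4,6-tris(benzyloxy)-2-methylbenzoic acid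
Conditions: KOH, DMSO–H2O, 100 °C; then 1 M HCl, 0 °C
Reagents that add atoms: potassium hydroxide [K+].[OH-]
Why: Saponification of a 2,6-disubstituted benzoate needs the poorly solvated hydroxide of aqueous DMSO at high temperature, which aryl benzyl ethers tolerate, and the free acid is required because its carboxylate is the activating group of the key step.

Step 7
Reactants: 10 3,4,6-tris(benzyloxy)-2-methylbenzoic acid; 5 1-[4-(benzyloxy)-2-heptyl-6-hydroxyphenyl]-3,3-bis(methylsulfanyl)prop-2-en-1-one
Product: 13 3,4,6-tris(benzyloxy)-2-{[7-(benzyloxy)-5-heptyl-4-oxo-4H-chromen-2-yl]methyl}benzoic acid, via dilithio dianion 11 (not isolated), via open-chain vinylogous thioester 12 (not isolated)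
Conditions: 10 (2.1 equiv), LDA (commercial solution, 5.3 equiv), THF, −78 → −10 °C, Ar; 5 (1.0 equiv) in THF, −78 °C → rt; MeOH, 45 °C; 1 M HCl, 0 °C
Reagents that add atoms: none
Why: LDA converts 10 into the carboxylate/benzylic dianion 11 (lateral lithiation of an o-toluic acid) and 5 into its lithium phenoxide, the CH2 carbon of 11 adds to the C(SMe)2 carbon of 5 (β-carbon of the enone, the future C2) and methanethiolate leaves to give 12, and once methanol has handed the proton back to the acidic CH2 group of 12 the ring-A phenoxide attacks the same carbon and expels the second methanethiolate. This copies the two events presumed for this part of the polyketide, namely the Claisen-type attack of a carboxyl-stabilised methylene carbanion on a carbon at the thioester oxidation level (5 is the S-methylated, non-enolisable form of the β-ketoacyl dithioester) and the closure of the pyrone by the ring-A phenol. The closest known reaction types are the displacement of SMe from α-oxoketene dithioacetals by carbanions, the base-induced closure of 2-hydroxyaryl β-(methylsulfanyl)enones to chromones and the condensation of lithiated orsellinates with 4-methoxy-2-pyrones. The γ-pyrone ring closes by a 6-endo-trig addition–elimination that forms O1–C2, and no stereocentre is created. The step needs 1,4- instead of 1,2-attack, which the delocalised benzylic anion (reversible 1,2-addition) and the ketone shielded by its two ortho substituents (heptyl and OLi) secure; it must not go on to a Staunton–Weinreb-type Claisen closure of C3 onto the ring-B carboxyl, which is excluded because that group is a lithium carboxylate and not an ester; and the phenoxide must win over the carboxylate in the second displacement, which its much higher nucleophilicity under the basic conditions secures. Should the phenoxide close first, the same carbon keeps one SMe group and is then substituted by 11, so both orders converge on 13, and the second equivalent of 11 acts only as base and returns as 10 on work-up.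

Step 8
Reactants: 13 3,4,6-tris(benzyloxy)-2-{[7-(benzyloxy)-5-heptyl-4-oxo-4H-chromen-2-yl]methyl}benzoic acid
Product: 14 2-[(5-heptyl-7-hydroxy-4-oxo-4H-chromen-2-yl)methyl]-3,4,6-trihydroxybenzoic acid (target)
Conditions: H2 (1 atm), 10% Pd/C, EtOAc–MeOH, rt; filtration under Ar
Reagents that add atoms: none
Why: Catalytic hydrogenolysis of the four aryl benzyl ethers under neutral, reductive conditions should leave the chromone C2=C3 bond and the carboxyl group untouched, as in the debenzylation of benzyloxychromones and -flavones, and avoids the acid- or base-induced decarboxylation and the autoxidation to which the product is prone.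

**Compound list**
1 | 5-heptylbenzene-1,3-diol (5-heptylresorcinol) | CCCCCCCc1cc(O)cc(O)c1 | starting material
2 | 1-(2,4-dihydroxy-6-heptylphenyl)ethan-1-iminium chloride | CCCCCCCc1cc(O)cc(O)c1C(C)=[NH2+].[Cl-] | intermediate
3 | 1-(2,4-dihydroxy-6-heptylphenyl)ethan-1-one | CCCCCCCc1cc(O)cc(O)c1C(C)=O | intermediate
4 | 1-[4-(benzyloxy)-2-heptyl-6-hydroxyphenyl]ethan-1-one | CCCCCCCc1cc(OCc2ccccc2)cc(O)c1C(C)=O | intermediate
5 | 1-[4-(benzyloxy)-2-heptyl-6-hydroxyphenyl]-3,3-bis(methylsulfanyl)prop-2-en-1-one | CCCCCCCc1cc(OCc2ccccc2)cc(O)c1C(=O)C=C(SC)SC | intermediate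
6 | methyl 2,4-dihydroxy-6-methylbenzoate (methyl orsellinate) | COC(=O)c1c(C)cc(O)cc1O | starting material
7 | methyl 4,6-dihydroxy-2-methyl-3-(sulfonatooxy)benzoate, potassium salt | COC(=O)c1c(C)c(OS(=O)(=O)[O-])c(O)cc1O.[K+] | intermediate
8 | methyl 3,4,6-trihydroxy-2-methylbenzoate | COC(=O)c1c(C)c(O)c(O)cc1O | intermediate
9 | methyl 3,4,6-tris(benzyloxy)-2-methylbenzoate | COC(=O)c1c(C)c(OCc2ccccc2)c(OCc2ccccc2)cc1OCc1ccccc1 | intermediate
10 | 3,4,6-tris(benzyloxy)-2-methylbenzoic acid | Cc1c(OCc2ccccc2)c(OCc2ccccc2)cc(OCc2ccccc2)c1C(=O)O | intermediate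
11 | lithium 3,4,6-tris(benzyloxy)-2-(lithiomethyl)benzoate | [Li]Cc1c(OCc2ccccc2)c(OCc2ccccc2)cc(OCc2ccccc2)c1C(=O)O[Li] | intermediate
12 | dilithium salt of 3,4,6-tris(benzyloxy)-2-{4-[4-(benzyloxy)-2-heptyl-6-hydroxyphenyl]-2-(methylsulfanyl)-4-oxobut-2-en-1-yl}benzoic acid (alkene geometry without consequence) | CCCCCCCc1cc(OCc2ccccc2)cc(O[Li])c1C(=O)C=C(SC)Cc1c(OCc2ccccc2)c(OCc2ccccc2)cc(OCc2ccccc2)c1C(=O)O[Li] | intermediate
13 | 3,4,6-tris(benzyloxy)-2-{[7-(benzyloxy)-5-heptyl-4-oxo-4H-chromen-2-yl]methyl}benzoic acid | CCCCCCCc1cc(OCc2ccccc2)cc2oc(Cc3c(OCc4ccccc4)c(OCc4ccccc4)cc(OCc4ccccc4)c3C(=O)O)cc(=O)c12 | intermediate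
14 | 2-[(5-heptyl-7-hydroxy-4-oxo-4H-chromen-2-yl)methyl]-3,4,6-trihydroxybenzoic acid | CCCCCCCc1cc(O)cc2oc(Cc3c(O)c(O)cc(O)c3C(=O)O)cc(=O)c12 | target

**Total step count:** 8. **Longest linear sequence:** 5 steps (1→2→3→7→8 or 4→5→6→7→8).

**Steps most likely to fail**

1. Step 7.
   - Risk: proton transfer from the first-formed 12 to 11 may outrun C–C bond formation. Attack on the donor-substituted, anionic acceptor may be sluggish. Part of the material may close through the carboxylate.
   - Fallback (sets out from 5 and 10, returns at 13): the two displacements are separated, and the polar C–C bond formation is replaced by a catalytic cross-coupling. Compound 5 is closed with K2CO3 in DMF at 80 °C to 7-(benzyloxy)-5-heptyl-2-(methylsulfanyl)-4H-chromen-4-one F1. Dianion 11, made from 10 as before, is transmetalated with ZnCl2 to lithium 3,4,6-tris(benzyloxy)-2-[(chlorozincio)methyl]benzoate F2. A Negishi-type coupling of F2 with the C–S bond of F1 (Pd(OAc)2, SPhos, THF, 25–50 °C), a reaction type known for benzylic zinc reagents and heteroaryl methyl thioethers, should give 13 after acidic work-up.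

2. Step 4.
   - Risk: low conversion, oxidative degradation of the electron-rich phenoxide, and competing ortho attack.
   - Fallback (sets out from 6, returns at 9): the oxygen is brought in through a halogen instead of by direct oxidation.
     - Compound 6 is dibenzylated (BnBr, K2CO3, DMF) to methyl 4,6-bis(benzyloxy)-2-methylbenzoate F3.
     - NBS in MeCN brominates para to the 6-benzyloxy group to give methyl 4,6-bis(benzyloxy)-3-bromo-2-methylbenzoate F4.
     - Miyaura borylation (B2pin2, Pd(dppf)Cl2, KOAc, dioxane, 90 °C) gives methyl 4,6-bis(benzyloxy)-2-methyl-3-(4,4,5,5-tetramethyl-1,3,2-dioxaborolan-2-yl)benzoate F5.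
     - Oxidation with H2O2/NaOH gives methyl 4,6-bis(benzyloxy)-3-hydroxy-2-methylbenzoate F6.
     - Benzylation of F6 gives 9.

3. Step 8.
   - Risk: catalyst poisoning by sulfur traces carried over from step 7, slow saturation of the pyrone C2=C3 bond, and autoxidation of the product during filtration.
   - Fallback (sets out from 13, returns at 14): Lewis-acid debenzylation with cation capture (BCl3, pentamethylbenzene, CH2Cl2, −78 °C, MeOH quench) replaces the metal-catalysed reduction. This fallback makes no new compound (F0).

**Further compounds**
F1 | step 7 | 7-(benzyloxy)-5-heptyl-2-(methylsulfanyl)-4H-chromen-4-one | CCCCCCCc1cc(OCc2ccccc2)cc2oc(SC)cc(=O)c12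
F2 | step 7 | lithium 3,4,6-tris(benzyloxy)-2-[(chlorozincio)methyl]benzoate | Cl[Zn]Cc1c(OCc2ccccc2)c(OCc2ccccc2)cc(OCc2ccccc2)c1C(=O)O[Li]
F3 | step 4 | methyl 4,6-bis(benzyloxy)-2-methylbenzoate | COC(=O)c1c(C)cc(OCc2ccccc2)cc1OCc1ccccc1
F4 | step 4 | methyl 4,6-bis(benzyloxy)-3-bromo-2-methylbenzoate | COC(=O)c1c(C)c(Br)c(OCc2ccccc2)cc1OCc1ccccc1
F5 | step 4 | methyl 4,6-bis(benzyloxy)-2-methyl-3-(4,4,5,5-tetramethyl-1,3,2-dioxaborolan-2-yl)benzoate | COC(=O)c1c(C)c(B2OC(C)(C)C(C)(C)O2)c(OCc2ccccc2)cc1OCc1ccccc1
F6 | step 4 | methyl 4,6-bis(benzyloxy)-3-hydroxy-2-methylbenzoate | COC(=O)c1c(C)c(O)c(OCc2ccccc2)cc1OCc1ccccc1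
F0 | step 8 | none | none
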